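Readings and results are calculated from invented constants, noise included.

1. Amounts first: this flask starts at 0.52 M of starting material with 1.20 equiv of reagent in the second phase, and the beta run, at 0.78 M, is what I have to read from.

- beta: starting material 0.78 M; reagent in the second phase 1.2 equiv; run made earlier
- flask: starting material 0.52 M; reagent in the second phase 1.20 equiv; time 3.0 d; volume of the second phase over the first 1.0

beta run (percent of the starting material charged)

| time / h | target / % | crystals / % | starting material / % |
|---|---|---|---|
| 0.667 | 5.4 | 1.8 | 88.6 |
| 2.00 | 17.3 | 11.6 | 68.4 |
| 3.00 | 23.1 | 18.4 | 59.2 |
| 5.00 | 31.9 | 30.8 | 42.8 |
| 8.00 | 43.4 | 42.9 | 25.4 |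

(standard deviation of a reading: 1 percentage point)

- what is said of target includes crystals
- in the second phase: reagent in the second phase; everything else is in the first
- charges count per volume of the first phase; a concentration in a rate is the amount of a species over the volume of its own phase; every rate counts per litre of the first phase
- crystals is a solid; its amount is given per volume of the solution
- the numbers in the tables scatter by 1 percentage point (one standard deviation)
- the earlier runs hold the two phases in the same ratio of volumes as the flask asked about

1. how much target and crystals together there is at 3.0 d, in percent of the starting material charged
2. concentration of target in solution at 3.0 d, in percent of saturation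

2. I need two times. The first comes from the beta run, where starting material falls from 88.6 % at 0.667 h to 25.4 % at 8.00 h. Read as a pseudo-first-order decay, this gives 5.87 h, the consumption life, the time in which starting material falls by a factor e.

3. The second time is the asked 3.0 d, which is 12.3 lives. Even if this more dilute flask runs slower, it should spend much of its time past consumption.

4. At 8.00 h the beta run has kept 58.2 % of the starting material it consumed. I take that share as my ceiling for y and commit to something below it.

5. The forecast says 60 % for y, above my ceiling, and 100 % for saturation: “That share stays roughly constant”.

6. The flask gives 53.2 % and 97.5 %.

    reagent in the reaction phase ⇌ reagent in the second phase, rate k1*([reagent in the reaction phase] - [reagent in the second phase]/K1) per volume of the first phase (partition coefficient = 10.0, kL = 1.50 h⁻¹)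
    starting material + reagent in the reaction phase → target (k = 4.80 M⁻¹ h⁻¹)
    reagent in the reaction phase + target → over-reacted product (k = 8.70 M⁻¹ h⁻¹)
    crystals ⇌ target, rate k4*(cs4 - [target]) while solid is left; crystals form when [target] > cs4 (solubility = 12.0 mM, k = 2.70 h⁻¹)
    target ⇌ isomer of the product (K = 0.550, k = 0.00920 h⁻¹)
    2 starting material → homo dimer (k = 0.0560 M⁻¹ h⁻¹)

7. The neighbour flask, read at 30 h, is 5.11 lives in and holds 58.2 % of target and crystals, with 14.1 % of over-reacted product and 5.0 % of starting material left. At 12.3 lives the asked flask holds 23.1 % of over-reacted product, and target and crystals have fallen by 5 percentage points. The low solubility of target is the main reason that target and crystals still stand so high at 3.0 d: the asked flask run without that low solubility holds 8.02 %, against 53.2 % with it.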